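Ring letters: upper chroman A/C (benzo/pyran), its aryl B, central arene D, lower chroman E/F (pyran/benzo). Ring D is purchased with its oxygen pattern fixed; its formyl group becomes C4 of ring C, its allyl group C3 and C2 of ring E. Both pyrans come from one reaction type, aminocatalytic annulation of an arylacetaldehyde with an ortho-quinone methide. The key step joins the aldehyde that carries the upper chroman with a salicyl alcohol; it exploits that C4 of ring E is a benzylic CH2 ortho to O1 on ring F and C3 is α to C2: enamine addition forges C3–C4, hemiacetalisation closes ring E at O1–C2, the catalyst sets C3. The C2 hydroxyl is reduced away.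

Key step: step 13

Remark: the anomeric C2 configuration of lactols 16 and 24 and the double-bond geometry of 12 are left open because later steps erase them; the sense of induction of the aminocatalyst is assigned from the usual enamine-shielding model.

Step 1
Reactants: 1 2,4-dihydroxy-6-methoxybenzaldehyde
Product: 2 4-(benzyloxy)-2-hydroxy-6-methoxybenzaldehyde
Conditions: BnBr (1.05 equiv), K2CO3 (1.0 equiv), acetone, 50 °C
Reagents that add atoms: benzyl bromide, BrCc1ccccc1
Why: Williamson etherification; the C2 hydroxyl is held in a hydrogen bond to the formyl group, so the more acidic para hydroxyl should be alkylated selectively.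

Step 2
Reactants: 2 4-(benzyloxy)-2-hydroxy-6-methoxybenzaldehyde
Product: 3 5-(benzyloxy)-2-formyl-3-methoxyphenyl trifluoromethanesulfonate
Conditions: Tf2O (1.2 equiv), pyridine, CH2Cl2, 0 °C
Reagents that add atoms: trifluoromethanesulfonic anhydride, O=S(=O)(OS(=O)(=O)C(F)(F)F)C(F)(F)F
Why: O-sulfonylation of the remaining phenol gives an aryl triflate that the ortho formyl group activates for oxidative addition.

Step 3
Reactants: 3 5-(benzyloxy)-2-formyl-3-methoxyphenyl trifluoromethanesulfonate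
Product: 4 4-(benzyloxy)-2-methoxy-6-(prop-2-en-1-yl)benzaldehyde
Conditions: allylSnBu3 (1.2 equiv), Pd(PPh3)4 (5 mol %), LiCl (3 equiv), DMF, 80 °C
Reagents that add atoms: allyltributylstannane, C=CC[Sn](CCCC)(CCCC)CCCC
Why: Migita–Kosugi–Stille coupling of the electron-poor aryl triflate with the allylstannane, LiCl assisting transmetalation, installs the masked acetaldehyde side chain.

Step 4
Reactants: 5 3-(benzyloxy)phenol
Product: 6 5-(benzyloxy)-2-iodophenol
Conditions: I2 (1.0 equiv), NaHCO3, THF/H2O, 0 °C to rt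
Reagents that add atoms: iodine, II
Why: electrophilic aromatic iodination of the phenoxide should take the less hindered ortho position, which is also para to the benzyloxy group.

Step 5
Reactants: 6 5-(benzyloxy)-2-iodophenol; 4 4-(benzyloxy)-2-methoxy-6-(prop-2-en-1-yl)benzaldehyde
Product: 9 5-(benzyloxy)-2-{[4-(benzyloxy)-2-methoxy-6-(prop-2-en-1-yl)phenyl](hydroxy)methyl}phenol (racemic), via magnesium iodophenolate 7 (not isolated), via magnesiated phenolate 8 (not isolated)
Conditions: i-PrMgCl·LiCl (2.1 equiv), THF, −20 °C; then 4, −20 °C to rt; NH4Cl (aq)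
Reagents that add atoms: none
Why: deprotonation followed by iodine–magnesium exchange gives an ortho-magnesiated phenolate whose 1,2-addition to the aldehyde delivers the free ortho-hydroxybenzhydrol directly; the carbinol centre is formed without control and is erased in step 9.

Step 6
Reactants: 10 3-hydroxy-2,4-dimethoxybenzaldehyde
Product: 11 3-(benzyloxy)-2,4-dimethoxybenzaldehyde
Conditions: BnBr (1.1 equiv), K2CO3, DMF, rt
Reagents that add atoms: benzyl bromide, BrCc1ccccc1
Why: Williamson etherification protects the only phenol of ring B against the periodate used in step 11.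

Step 7
Reactants: 11 3-(benzyloxy)-2,4-dimethoxybenzaldehyde
Product: 12 2-(benzyloxy)-1,3-dimethoxy-4-(2-methoxyethenyl)benzene (E/Z mixture)
Conditions: Ph3P(CH2OMe)Cl (1.3 equiv), KOtBu (1.3 equiv), THF, 0 °C to rt
Reagents that add atoms: (methoxymethyl)triphenylphosphonium chloride, COC[P+](c1ccccc1)(c1ccccc1)c1ccccc1.[Cl-]
Why: Wittig methoxymethylenation gives the one-carbon homologated enol ether, whose double-bond geometry is irrelevant.

Step 8
Reactants: 12 2-(benzyloxy)-1,3-dimethoxy-4-(2-methoxyethenyl)benzene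
Product: 13 [3-(benzyloxy)-2,4-dimethoxyphenyl]acetaldehyde
Conditions: HCl (2 M aq), THF, 40 °C; used at once
Reagents that add atoms: water, O
Why: acid hydrolysis of the enol ether unmasks the arylacetaldehyde, which is taken on directly because it enolises and self-condenses on storage.

Step 9
Reactants: 9 5-(benzyloxy)-2-{[4-(benzyloxy)-2-methoxy-6-(prop-2-en-1-yl)phenyl](hydroxy)methyl}phenol; 13 [3-(benzyloxy)-2,4-dimethoxyphenyl]acetaldehyde
Product: 16 (3R,4S)-7-(benzyloxy)-3-[3-(benzyloxy)-2,4-dimethoxyphenyl]-4-[4-(benzyloxy)-2-methoxy-6-(prop-2-en-1-yl)phenyl]-3,4-dihydro-2H-chromen-2-ol (3,4-trans; C2 anomers), via ortho-quinone methide 14 (not isolated), via catalyst enamine 15 (not isolated)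
Conditions: (R)-2-[diphenyl(trimethylsilyloxy)methyl]pyrrolidine (20 mol %), PhCO2H (20 mol %), 13 (1.5 equiv), CHCl3, 0 °C to rt
Reagents that add atoms: none
Why: aminocatalytic Michael addition–hemiacetalisation (formal [4+2] annulation) of an aldehyde enamine with an ortho-quinone methide formed by acid-assisted loss of water from the benzhydrol; the diphenyl(silyloxy)methyl group of the catalyst shields one enamine face so that C3 should form as R, and the anti approach to the aryl-bearing methide carbon, reinforced by the diequatorial preference in ring C, should give the 3,4-trans (4S) lactol.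

Step 10
Reactants: 16 upper lactol
Product: 17 (3R,4S)-7-(benzyloxy)-3-[3-(benzyloxy)-2,4-dimethoxyphenyl]-4-[4-(benzyloxy)-2-methoxy-6-(prop-2-en-1-yl)phenyl]-3,4-dihydro-2H-chromene
Conditions: Et3SiH (3 equiv), TFA (5 equiv), CH2Cl2, −40 to 0 °C
Reagents that add atoms: none
Why: ionic hydrogenation, in which TFA ionises the lactol to the aryloxocarbenium ion and Et3SiH reduces it; C4 is untouched, and any reversible proton loss at C3 would return the favoured trans isomer.

Step 11
Reactants: 17 upper chroman with allyl side chain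
Product: 19 2-{5-(benzyloxy)-2-[(3R,4S)-7-(benzyloxy)-3-[3-(benzyloxy)-2,4-dimethoxyphenyl]-3,4-dihydro-2H-chromen-4-yl]-3-methoxyphenyl}acetaldehyde, via vicinal diol 18 (not isolated)
Conditions: OsO4 (2 mol %), NaIO4 (4 equiv), 2,6-lutidine (2 equiv), 1,4-dioxane/H2O 3:1, rt; used at once
Reagents that add atoms: sodium periodate, [Na+].[O-]I(=O)(=O)=O (terminal oxidant; its oxygen reaches the product through catalytic OsO4, O=[Os](=O)(=O)=O)
Why: Lemieux–Johnson oxidation, in which OsO4-catalysed dihydroxylation of the only alkene and periodate cleavage of the diol give the arylacetaldehyde while 2,6-lutidine suppresses over-oxidation.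

Step 12
Reactants: 20 4-(benzyloxy)-2-hydroxybenzaldehyde
Product: 21 5-(benzyloxy)-2-(hydroxymethyl)phenol
Conditions: NaBH4 (1.0 equiv), MeOH/THF, 0 °C
Reagents that add atoms: none
Why: hydride reduction of the aldehyde gives the salicyl alcohol that serves as precursor of the ring F ortho-quinone methide.

Step 13
Reactants: 19 arylacetaldehyde carrying the upper chroman; 21 5-(benzyloxy)-2-(hydroxymethyl)phenol
Product: 24 (3R)-7-(benzyloxy)-3-{5-(benzyloxy)-2-[(3R,4S)-7-(benzyloxy)-3-[3-(benzyloxy)-2,4-dimethoxyphenyl]-3,4-dihydro-2H-chromen-4-yl]-3-methoxyphenyl}-3,4-dihydro-2H-chromen-2-ol (C2 anomers), via ortho-quinone methide 22 (not isolated), via catalyst enamine 23 (not isolated)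
Conditions: (R)-2-[diphenyl(trimethylsilyloxy)methyl]pyrrolidine (20 mol %), PhCO2H (40 mol %), CHCl3, 35 °C, slow addition of 21 (1.5–2 equiv)
Reagents that add atoms: none
Why: Benzoic acid assists loss of water from 21, helped by the para benzyloxy group, to give ortho-quinone methide 22 while 19 and the catalyst form (E)-enamine 23; the enamine α-carbon adds to the exocyclic methylene of 22 (C3–C4 bond, ring F rearomatised), the freed phenol oxygen then adds to the iminium carbon to form O1–C2, and hydrolysis releases the catalyst and lactol 24. The closest known reaction type is the aminocatalytic Michael addition–hemiacetalisation (formal [4+2]) annulation of aldehydes with ortho-quinone methides generated in situ. Ring E closes by 6-exo-trig addition of the phenol oxygen to the C2 iminium (or aldehyde) carbon. C3 is the only new stereocentre that is kept: the bulky diphenyl(silyloxy)methyl group of the catalyst blocks one face of the enamine so that 22 adds to the other, which for the (R)-catalyst should correspond to 3R, while the anomeric C2 centre forms as a mixture and is removed in step 14. The step needs the enamine to capture 22 faster than 22 oligomerises, which slow addition of 21 and the absence of any free phenol in 19 should secure, and it needs catalyst control to override the stereocentres of ring C, which lie five bonds from the reacting carbon. Closure to the lactol also masks the α-aryl aldehyde and so should protect C3 from epimerisation.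

Step 14
Reactants: 24 bis-chroman lactol
Product: 25 (3R,4S)-7-(benzyloxy)-4-{4-(benzyloxy)-2-[(3R)-7-(benzyloxy)-3,4-dihydro-2H-chromen-3-yl]-6-methoxyphenyl}-3-[3-(benzyloxy)-2,4-dimethoxyphenyl]-3,4-dihydro-2H-chromene
Conditions: Et3SiH (3 equiv), TFA (5 equiv), CH2Cl2, −40 to 0 °C
Reagents that add atoms: none
Why: ionic hydrogenation of the lactol through the aryloxocarbenium ion, run cold and with excess silane so that hydride capture at C2 outruns proton loss from C3.

Step 15
Reactants: 25 tetra-O-benzyl ether of the target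
Product: 26 (3R,4S)-4-{4-hydroxy-2-[(3R)-7-hydroxy-3,4-dihydro-2H-chromen-3-yl]-6-methoxyphenyl}-3-(3-hydroxy-2,4-dimethoxyphenyl)-3,4-dihydro-2H-chromen-7-ol
Conditions: H2 (1 atm), Pd/C (10 wt %), EtOAc/MeOH, rt
Reagents that add atoms: none
Why: hydrogenolysis of the four benzyl ethers; neither chroman C–O bond is benzylic and no stereocentre is labile under these conditions.

Compound list
1 | 2,4-dihydroxy-6-methoxybenzaldehyde | COc1cc(O)cc(O)c1C=O | starting material
2 | 4-(benzyloxy)-2-hydroxy-6-methoxybenzaldehyde | COc1cc(OCc2ccccc2)cc(O)c1C=O | intermediate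
3 | 5-(benzyloxy)-2-formyl-3-methoxyphenyl trifluoromethanesulfonate | COc1cc(OCc2ccccc2)cc(OS(=O)(=O)C(F)(F)F)c1C=O | intermediate
4 | 4-(benzyloxy)-2-methoxy-6-(prop-2-en-1-yl)benzaldehyde | COc1cc(OCc2ccccc2)cc(CC=C)c1C=O | intermediate
5 | 3-(benzyloxy)phenol | Oc1cccc(OCc2ccccc2)c1 | starting material
6 | 5-(benzyloxy)-2-iodophenol | Oc1cc(OCc2ccccc2)ccc1I | intermediate
7 | chloromagnesium 5-(benzyloxy)-2-iodophenolate | Cl[Mg]Oc1cc(OCc2ccccc2)ccc1I | intermediate
8 | chloromagnesium 5-(benzyloxy)-2-(chloromagnesio)phenolate | Cl[Mg]Oc1cc(OCc2ccccc2)ccc1[Mg]Cl | intermediate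
9 | 5-(benzyloxy)-2-{[4-(benzyloxy)-2-methoxy-6-(prop-2-en-1-yl)phenyl](hydroxy)methyl}phenol, racemic | COc1cc(OCc2ccccc2)cc(CC=C)c1C(O)c1ccc(OCc2ccccc2)cc1O | intermediate
10 | 3-hydroxy-2,4-dimethoxybenzaldehyde | COc1ccc(C=O)c(OC)c1O | starting material
11 | 3-(benzyloxy)-2,4-dimethoxybenzaldehyde | COc1ccc(C=O)c(OC)c1OCc1ccccc1 | intermediate
12 | 2-(benzyloxy)-1,3-dimethoxy-4-(2-methoxyethenyl)benzene, E/Z mixture | COC=Cc1ccc(OC)c(OCc2ccccc2)c1OC | intermediate
13 | [3-(benzyloxy)-2,4-dimethoxyphenyl]acetaldehyde | COc1ccc(CC=O)c(OC)c1OCc1ccccc1 | intermediate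
14 | 3-(benzyloxy)-6-{[4-(benzyloxy)-2-methoxy-6-(prop-2-en-1-yl)phenyl]methylidene}cyclohexa-2,4-dien-1-one | COc1cc(OCc2ccccc2)cc(CC=C)c1C=C1C=CC(OCc2ccccc2)=CC1=O | intermediate
15 | (2R)-1-[(E)-2-[3-(benzyloxy)-2,4-dimethoxyphenyl]ethenyl]-2-[diphenyl(trimethylsilyloxy)methyl]pyrrolidine | COc1ccc(/C=C/N2CCC[C@@H]2C(O[Si](C)(C)C)(c2ccccc2)c2ccccc2)c(OC)c1OCc1ccccc1 | intermediate
16 | (3R,4S)-7-(benzyloxy)-3-[3-(benzyloxy)-2,4-dimethoxyphenyl]-4-[4-(benzyloxy)-2-methoxy-6-(prop-2-en-1-yl)phenyl]-3,4-dihydro-2H-chromen-2-ol, 3,4-trans, C2 anomers | COc1ccc([C@@H]2C(O)Oc3cc(OCc4ccccc4)ccc3[C@H]2c2c(OC)cc(OCc3ccccc3)cc2CC=C)c(OC)c1OCc1ccccc1 | intermediate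
17 | (3R,4S)-7-(benzyloxy)-3-[3-(benzyloxy)-2,4-dimethoxyphenyl]-4-[4-(benzyloxy)-2-methoxy-6-(prop-2-en-1-yl)phenyl]-3,4-dihydro-2H-chromene | COc1ccc([C@@H]2COc3cc(OCc4ccccc4)ccc3[C@H]2c2c(OC)cc(OCc3ccccc3)cc2CC=C)c(OC)c1OCc1ccccc1 | intermediate
18 | 3-{5-(benzyloxy)-2-[(3R,4S)-7-(benzyloxy)-3-[3-(benzyloxy)-2,4-dimethoxyphenyl]-3,4-dihydro-2H-chromen-4-yl]-3-methoxyphenyl}propane-1,2-diol, carbinol epimers | COc1ccc([C@@H]2COc3cc(OCc4ccccc4)ccc3[C@H]2c2c(OC)cc(OCc3ccccc3)cc2CC(O)CO)c(OC)c1OCc1ccccc1 | intermediate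
19 | 2-{5-(benzyloxy)-2-[(3R,4S)-7-(benzyloxy)-3-[3-(benzyloxy)-2,4-dimethoxyphenyl]-3,4-dihydro-2H-chromen-4-yl]-3-methoxyphenyl}acetaldehyde | COc1ccc([C@@H]2COc3cc(OCc4ccccc4)ccc3[C@H]2c2c(OC)cc(OCc3ccccc3)cc2CC=O)c(OC)c1OCc1ccccc1 | intermediate
20 | 4-(benzyloxy)-2-hydroxybenzaldehyde | O=Cc1ccc(OCc2ccccc2)cc1O | starting material
21 | 5-(benzyloxy)-2-(hydroxymethyl)phenol | OCc1ccc(OCc2ccccc2)cc1O | intermediate
22 | 3-(benzyloxy)-6-methylidenecyclohexa-2,4-dien-1-one | C=C1C=CC(OCc2ccccc2)=CC1=O | intermediate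
23 | (E)-enamine of 19 with (R)-2-[diphenyl(trimethylsilyloxy)methyl]pyrrolidine | COc1ccc([C@@H]2COc3cc(OCc4ccccc4)ccc3[C@H]2c2c(OC)cc(OCc3ccccc3)cc2/C=C/N2CCC[C@@H]2C(O[Si](C)(C)C)(c2ccccc2)c2ccccc2)c(OC)c1OCc1ccccc1 | intermediate
24 | (3R)-7-(benzyloxy)-3-{5-(benzyloxy)-2-[(3R,4S)-7-(benzyloxy)-3-[3-(benzyloxy)-2,4-dimethoxyphenyl]-3,4-dihydro-2H-chromen-4-yl]-3-methoxyphenyl}-3,4-dihydro-2H-chromen-2-ol, C2 anomers | COc1ccc([C@@H]2COc3cc(OCc4ccccc4)ccc3[C@H]2c2c(OC)cc(OCc3ccccc3)cc2[C@@H]2C(O)Oc3cc(OCc4ccccc4)ccc3C2)c(OC)c1OCc1ccccc1 | intermediate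
25 | (3R,4S)-7-(benzyloxy)-4-{4-(benzyloxy)-2-[(3R)-7-(benzyloxy)-3,4-dihydro-2H-chromen-3-yl]-6-methoxyphenyl}-3-[3-(benzyloxy)-2,4-dimethoxyphenyl]-3,4-dihydro-2H-chromene | COc1ccc([C@@H]2COc3cc(OCc4ccccc4)ccc3[C@H]2c2c(OC)cc(OCc3ccccc3)cc2[C@@H]2COc3cc(OCc4ccccc4)ccc3C2)c(OC)c1OCc1ccccc1 | intermediate
26 | (3R,4S)-4-{4-hydroxy-2-[(3R)-7-hydroxy-3,4-dihydro-2H-chromen-3-yl]-6-methoxyphenyl}-3-(3-hydroxy-2,4-dimethoxyphenyl)-3,4-dihydro-2H-chromen-7-ol | COc1ccc([C@@H]2COc3cc(O)ccc3[C@H]2c2c(OC)cc(O)cc2[C@@H]2COc3cc(O)ccc3C2)c(OC)c1O | target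

Total step count: 15. Longest linear sequence: 10 steps (steps 1, 2, 3, 5, 9, 10, 11, 13, 14, 15).

Steps most likely to fail

1. Step 13. The unsubstituted quinone methide 22 may oligomerise or alkylate its own precursor faster than the enamine of the bulky, ortho-substituted aldehyde captures it, and the C3 configuration may erode by re-enolisation of the open hydroxy-aldehyde form. The fallback sets out from 19 and comes back at 26, using isoflavone chemistry instead of a quinone methide. Aldehyde 19 is treated at −78 °C with magnesiated phenolate 8 (made from 6 as in step 5) to give the secondary alcohol F1, which MnO2 in CH2Cl2 should oxidise to the 2-hydroxydeoxybenzoin F2. Heating F2 with N,N-dimethylformamide dimethyl acetal in toluene should give the enaminone F3, which closes by addition–elimination of the phenol oxygen at the new carbon (again the O1–C2 bond of ring E) to the isoflavone F4. Asymmetric transfer hydrogenation with RuCl(p-cymene)[(R,R)-TsDPEN] and HCO2H/Et3N should reduce the C2=C3 bond and then the ketone under dynamic kinetic resolution, giving the cis-(3R,4R)-isoflavan-4-ol F5. Hydrogenolysis over Pd/C in EtOH should remove the benzylic C4 hydroxyl together with the four benzyl groups and give 26.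

2. Step 9. Capture of the strongly stabilised quinone methide 14, whose methide carbon carries a di-ortho-substituted aryl group, may be slow. That would leave time for reversible O-alkylation or attack by the neighbouring allyl group. Poor facial selectivity at C4 would also lower the optical purity once C3 settles trans. The fallback sets out from 9 and 12 and comes back at 17, replacing enamine catalysis by chiral Brønsted acid catalysis. Benzhydrol 9 and enol ether 12 are combined under a BINOL-derived chiral phosphoric acid (for example 3,3′-bis(2,4,6-triisopropylphenyl)-BINOL hydrogen phosphate, enantiomer chosen by screening) in toluene over molecular sieves. An inverse-electron-demand oxa-Diels–Alder reaction of the ion-paired quinone methide with the electron-rich alkene should give the 2-methoxychroman F6, which Et3SiH/TFA reduces to 17 as in step 10.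

3. Step 14. The oxocarbenium ion may lose the C3 proton to a 4H-chromene before hydride capture, which would scramble the configuration at C3 of ring E, and prolonged acid may cleave benzyl ethers. The fallback sets out from 24 and comes back at 25 without a cationic intermediate. NaBH4 in MeOH/THF at 0 °C should reduce the open hydroxy-aldehyde tautomer of 24 to the phenol–primary alcohol F7. Intramolecular Mitsunobu etherification (PPh3, DIAD, THF, 0 °C) should then close ring E by SN2 displacement at C2, leaving C3 untouched, to give 25.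

Further compounds
F1 | step 13 | 1-[4-(benzyloxy)-2-hydroxyphenyl]-2-{5-(benzyloxy)-2-[(3R,4S)-7-(benzyloxy)-3-[3-(benzyloxy)-2,4-dimethoxyphenyl]-3,4-dihydro-2H-chromen-4-yl]-3-methoxyphenyl}ethan-1-ol, carbinol epimers | COc1ccc([C@@H]2COc3cc(OCc4ccccc4)ccc3[C@H]2c2c(OC)cc(OCc3ccccc3)cc2CC(O)c2ccc(OCc3ccccc3)cc2O)c(OC)c1OCc1ccccc1
F2 | step 13 | 1-[4-(benzyloxy)-2-hydroxyphenyl]-2-{5-(benzyloxy)-2-[(3R,4S)-7-(benzyloxy)-3-[3-(benzyloxy)-2,4-dimethoxyphenyl]-3,4-dihydro-2H-chromen-4-yl]-3-methoxyphenyl}ethan-1-one | COc1ccc([C@@H]2COc3cc(OCc4ccccc4)ccc3[C@H]2c2c(OC)cc(OCc3ccccc3)cc2CC(=O)c2ccc(OCc3ccccc3)cc2O)c(OC)c1OCc1ccccc1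
F3 | step 13 | 3-(dimethylamino)-2-aryl-1-[4-(benzyloxy)-2-hydroxyphenyl]prop-2-en-1-one, aryl being the ring D unit of F2 | COc1ccc([C@@H]2COc3cc(OCc4ccccc4)ccc3[C@H]2c2c(OC)cc(OCc3ccccc3)cc2C(=CN(C)C)C(=O)c2ccc(OCc3ccccc3)cc2O)c(OC)c1OCc1ccccc1
F4 | step 13 | 7-(benzyloxy)-3-{5-(benzyloxy)-2-[(3R,4S)-7-(benzyloxy)-3-[3-(benzyloxy)-2,4-dimethoxyphenyl]-3,4-dihydro-2H-chromen-4-yl]-3-methoxyphenyl}-4H-chromen-4-one | COc1ccc([C@@H]2COc3cc(OCc4ccccc4)ccc3[C@H]2c2c(OC)cc(OCc3ccccc3)cc2-c2coc3cc(OCc4ccccc4)ccc3c2=O)c(OC)c1OCc1ccccc1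
F5 | step 13 | (3R,4R)-7-(benzyloxy)-3-{5-(benzyloxy)-2-[(3R,4S)-7-(benzyloxy)-3-[3-(benzyloxy)-2,4-dimethoxyphenyl]-3,4-dihydro-2H-chromen-4-yl]-3-methoxyphenyl}-3,4-dihydro-2H-chromen-4-ol, 3,4-cis | COc1ccc([C@@H]2COc3cc(OCc4ccccc4)ccc3[C@H]2c2c(OC)cc(OCc3ccccc3)cc2[C@@H]2COc3cc(OCc4ccccc4)ccc3[C@@H]2O)c(OC)c1OCc1ccccc1
F6 | step 9 | (3R,4S)-7-(benzyloxy)-3-[3-(benzyloxy)-2,4-dimethoxyphenyl]-4-[4-(benzyloxy)-2-methoxy-6-(prop-2-en-1-yl)phenyl]-2-methoxy-3,4-dihydro-2H-chromene, C2 anomers | COc1ccc([C@@H]2C(OC)Oc3cc(OCc4ccccc4)ccc3[C@H]2c2c(OC)cc(OCc3ccccc3)cc2CC=C)c(OC)c1OCc1ccccc1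
F7 | step 14 | (2R)-3-[4-(benzyloxy)-2-hydroxyphenyl]-2-{5-(benzyloxy)-2-[(3R,4S)-7-(benzyloxy)-3-[3-(benzyloxy)-2,4-dimethoxyphenyl]-3,4-dihydro-2H-chromen-4-yl]-3-methoxyphenyl}propan-1-ol | COc1ccc([C@@H]2COc3cc(OCc4ccccc4)ccc3[C@H]2c2c(OC)cc(OCc3ccccc3)cc2[C@H](CO)Cc2ccc(OCc3ccccc3)cc2O)c(OC)c1OCc1ccccc1
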